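**Plan**
Numbering used here: ring C1 (C=O), C2=C3, C4 (OMe), C5 (CH2), C6 (quaternary); side chain C2′ (CHMe) and C1′ (carbinol).
Cuts: C1–C2 and C4–C5, both made in one step. C1, C6, C2′, C1′ and the carbinol oxygen are folded back into a γ-lactone (8, with C5 as CH2I); C2=C3–C4 is the Z-iodoalkene acetal 11.
Feature used: the free hydroxyl lies 1,4 to the ketone carbon, so the ketone can be carried as a lactone carbonyl. This temporary five-membered ring relays stereochemistry to C6, gives its acyl carbon to C2, and releases the hydroxyl when the six-membered ring forms.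
Forward: crotylboration, hydroboration, oxidative lactonization (lactone ring), two enolate alkylations and iodination give 8; 11 is made separately; the lactone-to-cyclohexenone ring switch then gives megaphone directly.
Stereochemistry: C1′ and C2′ come from one acid-catalysed Z-crotylboration; C6 is relayed by the cis 4-methyl/5-aryl lactone (allyl enters anti); C4 is relayed from C6 in the ring closure.

Key step: step 9

Remark: 3,3-dimethoxyprop-1-yne (propiolaldehyde dimethyl acetal, 9) is taken as a commercial material.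

Step 1
Reactants: 1 3,4,5-trimethoxybenzaldehyde; 2 (Z)-crotylboronic acid pinacol ester
Product: 3 (1R,2S)-2-methyl-1-(3,4,5-trimethoxyphenyl)but-3-en-1-ol
Conditions: (R)-3,3′-bis(2,4,6-triisopropylphenyl)-1,1′-binaphthyl-2,2′-diyl hydrogen phosphate (5 mol%), toluene, −30 °C; aqueous work-up
Reagents that add atoms: none
Why: Brønsted-acid-catalysed allylboration through a closed six-membered chair transition state, in which the Z-boronate gives the syn adduct and the (R)-configured acid should direct attack to the Re face of the aldehyde, setting C1′ (R) and C2′ (S) together.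

Step 2
Reactants: 3 (1R,2S)-2-methyl-1-(3,4,5-trimethoxyphenyl)but-3-en-1-ol
Product: 4 (1R,2S)-2-methyl-1-(3,4,5-trimethoxyphenyl)butane-1,4-diol
Conditions: 9-borabicyclo[3.3.1]nonane (2.2 equiv), THF, 0 °C to rt; then NaOH, H2O2
Reagents that add atoms: hydrogen peroxide (OO)
Why: Hydroboration–oxidation places boron, then oxygen, on the terminal carbon of the alkene (anti-Markovnikov) and touches no stereocenter.

Step 3
Reactants: 4 (1R,2S)-2-methyl-1-(3,4,5-trimethoxyphenyl)butane-1,4-diol
Product: 5 (4S,5R)-4-methyl-5-(3,4,5-trimethoxyphenyl)oxolan-2-one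
Conditions: (2,2,6,6-tetramethylpiperidin-1-yl)oxyl (cat.), PhI(OAc)2, CH2Cl2, rt
Reagents that add atoms: none
Why: Oxoammonium oxidation is selective for the primary alcohol; the aldehyde closes to the lactol with the benzylic hydroxyl and is oxidized on to the lactone, so the syn diol becomes the cis-4-methyl-5-aryl lactone.

Step 4
Reactants: 5 (4S,5R)-4-methyl-5-(3,4,5-trimethoxyphenyl)oxolan-2-one
Product: 6 (3R,4S,5R)-3-(hydroxymethyl)-4-methyl-5-(3,4,5-trimethoxyphenyl)oxolan-2-one
Conditions: LDA, THF, −78 °C; CH2O (gas); aq. NH4Cl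
Reagents that add atoms: formaldehyde (C=O)
Why: Aldol reaction of the lactone lithium enolate with formaldehyde, in which the hydroxymethyl group should enter anti to the 4-methyl group; this center is flattened again in step 5.

Step 5
Reactants: 6 (3R,4S,5R)-3-(hydroxymethyl)-4-methyl-5-(3,4,5-trimethoxyphenyl)oxolan-2-one
Product: 7 (3S,4S,5R)-3-(hydroxymethyl)-4-methyl-3-(prop-2-en-1-yl)-5-(3,4,5-trimethoxyphenyl)oxolan-2-one
Conditions: LDA (2.2 equiv), THF/DMPU, −78 to −30 °C; allyl bromide; aq. NH4Cl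
Reagents that add atoms: allyl bromide (C=CCBr)
Why: Fráter–Seebach-type alkylation of the alkoxide–enolate dianion, in which allyl bromide attacks the enolate face opposite to the cis 4-methyl and 5-aryl groups and so sets the quaternary carbon (future C6) with allyl trans to both.

Step 6
Reactants: 7 (3S,4S,5R)-3-(hydroxymethyl)-4-methyl-3-(prop-2-en-1-yl)-5-(3,4,5-trimethoxyphenyl)oxolan-2-one
Product: 8 (3R,4S,5R)-3-(iodomethyl)-4-methyl-3-(prop-2-en-1-yl)-5-(3,4,5-trimethoxyphenyl)oxolan-2-one
Conditions: PPh3, I2, imidazole, toluene, 80 °C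
Reagents that add atoms: iodine (II)
Why: Appel-type iodination, in which iodide displaces the alkoxyphosphonium group on heating at a neopentyl carbon that can neither eliminate nor epimerize.

Step 7
Reactants: 9 3,3-dimethoxyprop-1-yne
Product: 10 1-iodo-3,3-dimethoxyprop-1-yne
Conditions: N-iodosuccinimide, AgNO3 (10 mol%), acetone, rt
Reagents that add atoms: N-iodosuccinimide (O=C1CCC(=O)N1I)
Why: Silver-catalysed electrophilic iodination of the terminal alkyne C–H.

Step 8
Reactants: 10 1-iodo-3,3-dimethoxyprop-1-yne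
Product: 11 (Z)-1-iodo-3,3-dimethoxyprop-1-ene
Conditions: 2-nitrobenzenesulfonylhydrazide, Et3N, THF/i-PrOH, rt
Reagents that add atoms: none
Why: Diimide reduction transfers two hydrogens syn to the iodoalkyne and should give the Z-iodoalkene needed for a cis C2=C3 bond, leaving the acetal and the C–I bond intact.

Step 9
Reactants: 8 (3R,4S,5R)-3-(iodomethyl)-4-methyl-3-(prop-2-en-1-yl)-5-(3,4,5-trimethoxyphenyl)oxolan-2-one; 11 (Z)-1-iodo-3,3-dimethoxyprop-1-ene
Product: 16 megaphone, via vinyllithium 12 (not isolated), via lactol alkoxide 13 (not isolated), via alkyllithium 14 (not isolated), via alkylcopper 15 (not isolated)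
Conditions: t-BuLi (2 equiv), Et2O, −78 °C (on 11); 8, THF, −78 °C; t-BuLi (2 equiv), −78 °C; CuBr·SMe2; BF3·OEt2, −78 to −40 °C; aq. NH4Cl
Reagents that add atoms: none
Why: Proposed new method: vinyllithium 12 adds once to the lactone carbonyl of 8 (C1–C2) to give lactol alkoxide 13, which masks the new ketone while iodine–lithium exchange and transmetalation turn the neopentyl iodide into alkylcopper 15; BF3 then ionizes the allylic dimethyl acetal, the C–Cu bond attacks the oxocarbenium carbon (C4–C5), and work-up opens the lactol to the hydroxy enone. The closest known reaction types are the single addition of organolithiums to γ-lactones, Parham-type halogen–lithium exchange beside a masked carbonyl group, and the BF3-promoted substitution of acetals by organocopper reagents; what is new is their union into a ring switch from lactone to cyclohexenone. The six-membered ring closes in a 6-exo-trig mode onto the exocyclic C=O+ bond of the oxocarbenium ion. C4 is set by substrate control: in the half-chair transition state the methoxy group should lie pseudo-equatorial and anti to the pseudo-axial allyl group on C6, which places OMe cis to the side chain. The step needs mono-addition and chemoselectivity in the first stage (at −78 °C the lactol alkoxide holds and the less basic vinyllithium does not exchange with the alkyl iodide), attack at the acetal carbon and not at the far allyl terminus (that would close a four-membered ring), and a cis C2=C3 bond (fixed by the Z-iodide 11).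

**Compound list**
1 | 3,4,5-trimethoxybenzaldehyde | O=Cc1cc(OC)c(OC)c(OC)c1 | starting material
2 | (Z)-crotylboronic acid pinacol ester, 2-[(2Z)-but-2-en-1-yl]-4,4,5,5-tetramethyl-1,3,2-dioxaborolane | C/C=C\CB1OC(C)(C)C(C)(C)O1 | starting material
3 | (1R,2S)-2-methyl-1-(3,4,5-trimethoxyphenyl)but-3-en-1-ol | C=C[C@H](C)[C@@H](O)c1cc(OC)c(OC)c(OC)c1 | intermediate
4 | (1R,2S)-2-methyl-1-(3,4,5-trimethoxyphenyl)butane-1,4-diol | OCC[C@H](C)[C@@H](O)c1cc(OC)c(OC)c(OC)c1 | intermediate
5 | (4S,5R)-4-methyl-5-(3,4,5-trimethoxyphenyl)oxolan-2-one (methyl and aryl cis) | O=C1C[C@H](C)[C@H](c2cc(OC)c(OC)c(OC)c2)O1 | intermediate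
6 | (3R,4S,5R)-3-(hydroxymethyl)-4-methyl-5-(3,4,5-trimethoxyphenyl)oxolan-2-one | O=C1[C@@H](CO)[C@H](C)[C@H](c2cc(OC)c(OC)c(OC)c2)O1 | intermediate
7 | (3S,4S,5R)-3-(hydroxymethyl)-4-methyl-3-(prop-2-en-1-yl)-5-(3,4,5-trimethoxyphenyl)oxolan-2-one (allyl trans to methyl and aryl) | O=C1[C@](CC=C)(CO)[C@H](C)[C@H](c2cc(OC)c(OC)c(OC)c2)O1 | intermediate
8 | (3R,4S,5R)-3-(iodomethyl)-4-methyl-3-(prop-2-en-1-yl)-5-(3,4,5-trimethoxyphenyl)oxolan-2-one | O=C1[C@](CC=C)(CI)[C@H](C)[C@H](c2cc(OC)c(OC)c(OC)c2)O1 | intermediate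
9 | 3,3-dimethoxyprop-1-yne | C#CC(OC)OC | starting material
10 | 1-iodo-3,3-dimethoxyprop-1-yne | IC#CC(OC)OC | intermediate
11 | (Z)-1-iodo-3,3-dimethoxyprop-1-ene | I/C=C\C(OC)OC | intermediate
12 | (Z)-(3,3-dimethoxyprop-1-en-1-yl)lithium, formed in the flask | [Li]/C=C\C(OC)OC | intermediate
13 | lactol lithium alkoxide: lithium 2-[(Z)-3,3-dimethoxyprop-1-enyl]-3-(iodomethyl)-4-methyl-3-(prop-2-en-1-yl)-5-(3,4,5-trimethoxyphenyl)oxolan-2-olate, alkenyl group cis to allyl, other centers as in 8; formed in the flask | [Li]O[C@]1(/C=C\C(OC)OC)[C@](CC=C)(CI)[C@H](C)[C@H](c2cc(OC)c(OC)c(OC)c2)O1 | intermediate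
14 | alkyllithium: the 3-(lithiomethyl) analogue of 13, formed in the flask | [Li]O[C@]1(/C=C\C(OC)OC)[C@](CC=C)(C[Li])[C@H](C)[C@H](c2cc(OC)c(OC)c(OC)c2)O1 | intermediate
15 | alkylcopper: the 3-(cupriomethyl) analogue of 13, formed in the flask | [Li]O[C@]1(/C=C\C(OC)OC)[C@](CC=C)(C[Cu])[C@H](C)[C@H](c2cc(OC)c(OC)c(OC)c2)O1 | intermediate
16 | megaphone, (4R,6R)-6-[(1R,2S)-1-hydroxy-1-(3,4,5-trimethoxyphenyl)propan-2-yl]-4-methoxy-6-(prop-2-en-1-yl)cyclohex-2-en-1-one | C=CC[C@]1([C@H](C)[C@@H](O)c2cc(OC)c(OC)c(OC)c2)C[C@@H](OC)C=CC1=O | target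

**Step count**
Total: 9 steps. Longest linear sequence: 7 steps (steps 1–6 and 9).

**Steps most likely to fail**

1. Step 9 (bears the label "Proposed new method:").
What may go wrong: the lactol alkoxide may open before the copper reagent is formed, so that the alkyllithium adds to the unmasked ketone (three-membered ring closure). The keto-oxocarbenium ion may close on oxygen and aromatize to a furan. Facial selectivity at C4 may be poor.
Fallback with known chemistry, from 8 back to 16: iodine–zinc exchange of 8 with Et2Zn (cat. CuI, 50 °C) should give the dialkylzinc F1. Its addition to freshly made (Z)-3-iodoprop-2-enal F2 (from ethyl (Z)-3-iodoacrylate and DIBAL-H) is catalysed by Ti(OiPr)4 and (1S,2S)-1,2-bis(trifluoromethanesulfonamido)cyclohexane in toluene at −20 °C. Catalyst control (Re-face attack) should set C4 and give the allylic alcohol F3. Methylation with MeOTf and 2,6-di-tert-butyl-4-methylpyridine should give the methyl ether F4. Iodine–lithium exchange (t-BuLi, Et2O, −100 °C) with Parham-type attack of the vinyllithium on the lactone carbonyl should then give 16. Here the two ring bonds are made in separate steps.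

2. Step 5.
What may go wrong: the alkoxide–enolate dianion may lose formaldehyde (retro-aldol), or the alkoxide may be allylated on oxygen.
Fallback, from 5 back to 7: alkylation of the enolate of 5 (LDA, THF, −78 °C) with 4-methoxybenzyl chloromethyl ether should give the ether F5. A second enolate alkylation (LDA, allyl bromide), with the same facial argument, should give the quaternary lactone F6. Oxidative removal of the 4-methoxybenzyl group (DDQ, CH2Cl2/H2O) returns to 7.

3. Step 6.
What may go wrong: displacement at the neopentyl carbon may be slow, and the alkoxyphosphonium ion may be diverted by the neighbouring lactone carbonyl or the alkene.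
Fallback, from 5 back to 8, avoiding substitution at the neopentyl carbon: alkylation of the enolate of 5 with tert-butyl bromoacetate should give the ester F7. Allylation (LDA, allyl bromide) should give the quaternary ester F8. Cleavage of the tert-butyl ester (CF3CO2H, CH2Cl2) should give the acid F9. Conversion through the acid chloride into the N-hydroxypyridine-2-thione ester F10, followed by photolysis with iodoform (Barton decarboxylative iodination), should give 8.

**Further compounds**
F1 | step 9 | bis{[(3R,4S,5R)-4-methyl-2-oxo-3-(prop-2-en-1-yl)-5-(3,4,5-trimethoxyphenyl)oxolan-3-yl]methyl}zinc | C=CC[C@@]1(C[Zn]C[C@]2(CC=C)[C@H](C)[C@H](c3cc(OC)c(OC)c(OC)c3)OC2=O)[C@H](C)[C@H](c2cc(OC)c(OC)c(OC)c2)OC1=O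
F2 | step 9 | (Z)-3-iodoprop-2-enal | O=C/C=C\I
F3 | step 9 | (3R,4S,5R)-3-[(2R,3Z)-2-hydroxy-4-iodobut-3-en-1-yl]-4-methyl-3-(prop-2-en-1-yl)-5-(3,4,5-trimethoxyphenyl)oxolan-2-one | C=CC[C@@]1(C[C@@H](O)/C=C\I)[C@H](C)[C@H](c2cc(OC)c(OC)c(OC)c2)OC1=O
F4 | step 9 | (3R,4S,5R)-3-[(2R,3Z)-4-iodo-2-methoxybut-3-en-1-yl]-4-methyl-3-(prop-2-en-1-yl)-5-(3,4,5-trimethoxyphenyl)oxolan-2-one | C=CC[C@@]1(C[C@@H](OC)/C=C\I)[C@H](C)[C@H](c2cc(OC)c(OC)c(OC)c2)OC1=O
F5 | step 5 | (3R,4S,5R)-3-{[(4-methoxyphenyl)methoxy]methyl}-4-methyl-5-(3,4,5-trimethoxyphenyl)oxolan-2-one | O=C1[C@@H](COCc2ccc(OC)cc2)[C@H](C)[C@H](c2cc(OC)c(OC)c(OC)c2)O1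
F6 | step 5 | (3S,4S,5R)-3-{[(4-methoxyphenyl)methoxy]methyl}-4-methyl-3-(prop-2-en-1-yl)-5-(3,4,5-trimethoxyphenyl)oxolan-2-one | O=C1[C@](CC=C)(COCc2ccc(OC)cc2)[C@H](C)[C@H](c2cc(OC)c(OC)c(OC)c2)O1
F7 | step 6 | tert-butyl 2-[(3S,4S,5R)-4-methyl-2-oxo-5-(3,4,5-trimethoxyphenyl)oxolan-3-yl]acetate | O=C1[C@@H](CC(=O)OC(C)(C)C)[C@H](C)[C@H](c2cc(OC)c(OC)c(OC)c2)O1
F8 | step 6 | tert-butyl 2-[(3R,4S,5R)-4-methyl-2-oxo-3-(prop-2-en-1-yl)-5-(3,4,5-trimethoxyphenyl)oxolan-3-yl]acetate | O=C1[C@](CC=C)(CC(=O)OC(C)(C)C)[C@H](C)[C@H](c2cc(OC)c(OC)c(OC)c2)O1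
F9 | step 6 | 2-[(3R,4S,5R)-4-methyl-2-oxo-3-(prop-2-en-1-yl)-5-(3,4,5-trimethoxyphenyl)oxolan-3-yl]acetic acid | O=C1[C@](CC=C)(CC(=O)O)[C@H](C)[C@H](c2cc(OC)c(OC)c(OC)c2)O1
F10 | step 6 | 2-sulfanylidenepyridin-1(2H)-yl 2-[(3R,4S,5R)-4-methyl-2-oxo-3-(prop-2-en-1-yl)-5-(3,4,5-trimethoxyphenyl)oxolan-3-yl]acetate | O=C1[C@](CC=C)(CC(=O)ON2C=CC=CC2=S)[C@H](C)[C@H](c2cc(OC)c(OC)c(OC)c2)O1
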